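**Strategy.** Everything rests on cutting the dihydropyran ring B of the chroman across C4–C3 and O1–C2. Ring A is unmasked as an ortho-quinone methide (O1=C8a–C4a=C4H2) and ring B is closed in one catalytic, enantioselective inverse-demand oxa-[4+2] cycloaddition with the vinylsilane Me2C=CH–SiMe2Bn, whose silicon is the latent C3 hydroxyl. The step exploits the ortho relation of O1 and C4 on ring A, the gem-dimethyl carbon C2 (tertiary cation character fixes the regiochemistry) and the C8 benzoyl carbonyl, which together with O1 chelates a chiral copper Lewis acid. The precursor is a 2-hydroxybenzyl alcohol with both other phenols silylated; oxidation with retention and C6 geranylation follow.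

Key step: step 4

Remark on numbering: chroman numbering is used for the target and all bicyclic compounds (O1, C2 gem-dimethyl, C3 carbinol, C4 methylene, C4a, C5 OH, C6 geranyl, C7 OH, C8 benzoyl, C8a); ring A is the benzene ring, ring B the dihydropyran ring.
Assumption: paraformaldehyde is written as its monomer; compounds 1, 2, 4, 5, 8 (THF solution), 9, 13 and 16 are taken as commercial; (S,S)-tBu-box is 2,2'-(propane-2,2-diyl)bis[(4S)-4-tert-butyl-4,5-dihydro-1,3-oxazole].

**Step 1**
Reactants: 1 (2,4,6-trihydroxyphenyl)(phenyl)methanone; 2 chlorotri(propan-2-yl)silane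
Product: 3 {2-hydroxy-4,6-bis[(triisopropylsilyl)oxy]phenyl}(phenyl)methanone
Conditions: TIPSCl (2.2 equiv), imidazole, DMF, 0 °C to rt
Reagents that add atoms: chlorotri(propan-2-yl)silane (2), CC(C)[Si](Cl)(C(C)C)C(C)C
Why: Silyl ether formation on phenols: the two hydroxyls flanking the benzoyl group are equivalent, and once one of them and the para hydroxyl are silylated the last one is locked in a hydrogen bond to the carbonyl and shielded, so the reaction should stop at 3.

**Step 2**
Reactants: 3 {2-hydroxy-4,6-bis[(triisopropylsilyl)oxy]phenyl}(phenyl)methanone; 4 paraformaldehyde; 5 phenylboronic acid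
Product: 7 {2-hydroxy-3-(hydroxymethyl)-4,6-bis[(triisopropylsilyl)oxy]phenyl}(phenyl)methanone, via benzodioxaborin 6 (not isolated)
Conditions: PhB(OH)2 (1.2 equiv), (CH2O)n, EtCO2H (cat.), toluene, reflux, Dean–Stark; then propane-1,3-diol, THF, rt
Reagents that add atoms: formaldehyde from paraformaldehyde (4), C=O
Why: Nagata ortho-hydroxymethylation: the aryl ester of phenylboronic acid binds formaldehyde and delivers it through a six-membered transition state to the carbon ortho to the one free hydroxyl, giving benzodioxaborin 6 that the diol then transesterifies to free 7, while the other ring CH is not ortho to a free hydroxyl and is flanked by two bulky silyloxy groups.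

**Step 3**
Reactants: 8 (2-methylprop-1-en-1-yl)magnesium bromide; 9 benzyl(chloro)dimethylsilane
Product: 10 benzyl(dimethyl)(2-methylprop-1-en-1-yl)silane
Conditions: THF, 0 °C to rt
Reagents that add atoms: benzyl(chloro)dimethylsilane (9), C[Si](C)(Cl)Cc1ccccc1
Why: Nucleophilic substitution at silicon by an alkenyl Grignard reagent, a standard route to alkenylsilanes that creates no stereocentre.

**Step 4**
Reactants: 7 {2-hydroxy-3-(hydroxymethyl)-4,6-bis[(triisopropylsilyl)oxy]phenyl}(phenyl)methanone; 10 benzyl(dimethyl)(2-methylprop-1-en-1-yl)silane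
Product: 12 {(3R)-3-[benzyl(dimethyl)silyl]-2,2-dimethyl-5,7-bis[(triisopropylsilyl)oxy]-3,4-dihydro-2H-chromen-8-yl}(phenyl)methanone, via ortho-quinone methide 11 (not isolated)
Conditions: Cu(SbF6)2 (10 mol%, from CuCl2 and AgSbF6), (S,S)-tBu-box (11 mol%), 10 (3 equiv), 4 Å molecular sieves, CH2Cl2, −20 °C to rt
Reagents that add atoms: benzyl(dimethyl)(2-methylprop-1-en-1-yl)silane (10), CC(C)=C[Si](C)(C)Cc1ccccc1
Why: Proposed new method: the divalent copper Lewis acid dehydrates 7 to the ortho-quinone methide 11 and holds it as a six-membered chelate through the C8a carbonyl oxygen and the benzoyl oxygen; the alkene then adds in an asynchronous inverse-electron-demand oxa-[4+2] cycloaddition in which the C4–C3 bond leads and the O1–C2 bond follows as the chelated oxygen collapses onto the developing tertiary, beta-silyl-stabilised cation at C2. The closest known reactions are the thermal and Lewis-acid hetero-Diels–Alder reaction of ortho-quinone methides with alkenes to give chromans and the copper bis(oxazoline)-catalysed inverse-demand hetero-Diels–Alder reaction of chelating 1-oxadienes; new are the vinylsilane as the 2π partner and absolute control on an unsubstituted methide. Ring B, the six-membered dihydropyran, is closed by this [4+2] cycloaddition, both new ring bonds forming on the same face of the heterodiene. C3, the only new stereocentre, is set by the catalyst: one tert-butyl group of the (S,S) ligand shields one face of the chelated heterodiene near C4 and the silyl group takes the exo position away from the C5 silyloxy group, which by the square-planar chelate model should give 3R (the antipodal ligand is available should the sense prove opposite). The step needs regioselectivity (silicon-bearing carbon to C4, CMe2 to O1), secured by the tertiary cation at C2 and the beta-silicon effect; site selectivity for O1, secured because it is the only free ortho oxygen (O5 is a silyl ether); and ring closure ahead of loss of silicon, favoured by the chelated, non-nucleophilic medium at low temperature.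

**Step 5**
Reactants: 12 {(3R)-3-[benzyl(dimethyl)silyl]-2,2-dimethyl-5,7-bis[(triisopropylsilyl)oxy]-3,4-dihydro-2H-chromen-8-yl}(phenyl)methanone; 13 hydrogen peroxide
Product: 15 [(3R)-3,5,7-trihydroxy-2,2-dimethyl-3,4-dihydro-2H-chromen-8-yl](phenyl)methanone, via silanol 14 (not isolated)
Conditions: Bu4NF (5 equiv), THF, 0 °C to rt; then KHCO3, 30% aq H2O2, MeOH, 40 °C
Reagents that add atoms: hydrogen peroxide (13), OO
Why: Tamao–Fleming oxidation of a benzyldimethylsilyl group: fluoride cleaves both aryl silyl ethers and then the benzyl–silicon bond to give silanol 14, and hydroperoxide on silicon triggers migration of C3 from silicon to oxygen with retention so that 3R is kept, the early bis-phenoxide making O1 a poor leaving group and thereby suppressing elimination of silicon across C3–C2.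

**Step 6**
Reactants: 15 [(3R)-3,5,7-trihydroxy-2,2-dimethyl-3,4-dihydro-2H-chromen-8-yl](phenyl)methanone; 16 geranyl bromide
Product: 17 {(3R)-6-[(2E)-3,7-dimethylocta-2,6-dien-1-yl]-3,5,7-trihydroxy-2,2-dimethyl-3,4-dihydro-2H-chromen-8-yl}(phenyl)methanone
Conditions: geranyl bromide (1.1 equiv), 10% aq KOH, 0 °C to rt
Reagents that add atoms: geranyl bromide (16), CC(C)=CCC/C(C)=C/CBr
Why: C-alkylation of a phloroglucinol-type phenoxide with an allylic bromide (SN2, E geometry of the geranyl unit untouched): C6 is the only unsubstituted carbon of ring A and the aqueous medium favours C- over O-alkylation, the secondary C3 hydroxyl staying un-ionised.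

**Compound list**
1 | (2,4,6-trihydroxyphenyl)(phenyl)methanone (2,4,6-trihydroxybenzophenone) | O=C(c1ccccc1)c1c(O)cc(O)cc1O | starting material
2 | chlorotri(propan-2-yl)silane | CC(C)[Si](Cl)(C(C)C)C(C)C | starting material
3 | {2-hydroxy-4,6-bis[(triisopropylsilyl)oxy]phenyl}(phenyl)methanone | O=C(c1ccccc1)c1c(O)cc(O[Si](C(C)C)(C(C)C)C(C)C)cc1O[Si](C(C)C)(C(C)C)C(C)C | intermediate
4 | paraformaldehyde, written as formaldehyde | C=O | starting material
5 | phenylboronic acid | OB(O)c1ccccc1 | starting material
6 | phenyl{2-phenyl-5,7-bis[(triisopropylsilyl)oxy]-4H-1,3,2-benzodioxaborinin-8-yl}methanone | O=C(c1ccccc1)c1c2OB(c3ccccc3)OCc2c(O[Si](C(C)C)(C(C)C)C(C)C)cc1O[Si](C(C)C)(C(C)C)C(C)C | intermediate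
7 | {2-hydroxy-3-(hydroxymethyl)-4,6-bis[(triisopropylsilyl)oxy]phenyl}(phenyl)methanone | O=C(c1ccccc1)c1c(O)c(CO)c(O[Si](C(C)C)(C(C)C)C(C)C)cc1O[Si](C(C)C)(C(C)C)C(C)C | intermediate
8 | (2-methylprop-1-en-1-yl)magnesium bromide | CC(C)=C[Mg]Br | starting material
9 | benzyl(chloro)dimethylsilane | C[Si](C)(Cl)Cc1ccccc1 | starting material
10 | benzyl(dimethyl)(2-methylprop-1-en-1-yl)silane | CC(C)=C[Si](C)(C)Cc1ccccc1 | intermediate
11 | 2-benzoyl-6-methylidene-3,5-bis[(triisopropylsilyl)oxy]cyclohexa-2,4-dien-1-one (copper-bound ortho-quinone methide) | C=C1C(=O)C(C(=O)c2ccccc2)=C(O[Si](C(C)C)(C(C)C)C(C)C)C=C1O[Si](C(C)C)(C(C)C)C(C)C | intermediate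
12 | {(3R)-3-[benzyl(dimethyl)silyl]-2,2-dimethyl-5,7-bis[(triisopropylsilyl)oxy]-3,4-dihydro-2H-chromen-8-yl}(phenyl)methanone | O=C(c1ccccc1)c1c(O[Si](C(C)C)(C(C)C)C(C)C)cc(O[Si](C(C)C)(C(C)C)C(C)C)c2c1OC(C)(C)[C@H]([Si](C)(C)Cc3ccccc3)C2 | intermediate
13 | hydrogen peroxide | OO | starting material
14 | {(3R)-5,7-dihydroxy-3-[hydroxy(dimethyl)silyl]-2,2-dimethyl-3,4-dihydro-2H-chromen-8-yl}(phenyl)methanone | O=C(c1ccccc1)c1c(O)cc(O)c2c1OC(C)(C)[C@H]([Si](C)(C)O)C2 | intermediate
15 | [(3R)-3,5,7-trihydroxy-2,2-dimethyl-3,4-dihydro-2H-chromen-8-yl](phenyl)methanone | O=C(c1ccccc1)c1c(O)cc(O)c2c1OC(C)(C)[C@H](O)C2 | intermediate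
16 | geranyl bromide, (2E)-1-bromo-3,7-dimethylocta-2,6-diene | CC(C)=CCC/C(C)=C/CBr | starting material
17 | {(3R)-6-[(2E)-3,7-dimethylocta-2,6-dien-1-yl]-3,5,7-trihydroxy-2,2-dimethyl-3,4-dihydro-2H-chromen-8-yl}(phenyl)methanone | CC(C)=CCC/C(C)=C/Cc1c(O)c2c(c(C(=O)c3ccccc3)c1O)OC(C)(C)[C@H](O)C2 | target

**Totals.** Total step count: 6. Longest linear sequence: 5 steps (steps 1, 2, 4, 5 and 6; step 3 is the side branch to the alkene).

**Steps most likely to fail**

1. Step 4 (bears the label "Proposed new method:"). What may go wrong: poor discrimination between the two faces of the heterodiene or between exo and endo placement of silicon, and loss of silicon from the beta-silyl cation before ring closure, which would open the way to a ring-opened ortho-prenyl phenol. The fallback uses known chemistry, sets out from 7 and comes back to the route at 15; it forms C4–C3 and O1–C2 in separate operations. Conjugate addition of (2-methylprop-1-en-1-yl)boronic acid to the thermally generated ortho-quinone methide (2,2'-biphenol cat., toluene, 80 °C) should give the ortho-prenyl phenol {2-hydroxy-3-(3-methylbut-2-en-1-yl)-4,6-bis[(triisopropylsilyl)oxy]phenyl}(phenyl)methanone F1. Shi epoxidation (D-fructose-derived ketone 1,2:4,5-di-O-isopropylidene-β-D-erythro-2,3-hexodiulo-2,6-pyranose, KHSO5, K2CO3, MeCN/dimethoxymethane/water, 0 °C) should give the (R)-epoxide {3-{[(2R)-3,3-dimethyloxiran-2-yl]methyl}-2-hydroxy-4,6-bis[(triisopropylsilyl)oxy]phenyl}(phenyl)methanone F2. Camphorsulfonic acid in CH2Cl2 should induce 6-endo opening at the tertiary carbon by the phenol, leaving the carbinol centre untouched, to give the silyl-protected chromanol {(3R)-3-hydroxy-2,2-dimethyl-5,7-bis[(triisopropylsilyl)oxy]-3,4-dihydro-2H-chromen-8-yl}(phenyl)methanone F3, and Bu4NF in THF then gives 15.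

2. Step 5. What may go wrong: elimination of the C3 silicon with cleavage of the O1–C2 bond under fluoride or base, sluggish oxidation of the hindered C3–Si bond, or over-oxidation of the electron-rich phenolate ketone by peroxide. The fallback replaces silicon by boron as the latent hydroxyl, sets out from 7 and comes back at 15. The conditions of step 4 with commercial 4,4,5,5-tetramethyl-2-(2-methylprop-1-en-1-yl)-1,3,2-dioxaborolane should give the boronate phenyl{(3R)-2,2-dimethyl-3-(4,4,5,5-tetramethyl-1,3,2-dioxaborolan-2-yl)-5,7-bis[(triisopropylsilyl)oxy]-3,4-dihydro-2H-chromen-8-yl}methanone F4. NaBO3·4H2O in THF/water oxidises the C–B bond with retention while the phenols stay silylated and no fluoride is present, giving the silyl-protected chromanol F3 of the first fallback, which Bu4NF converts to 15.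

3. Step 6. What may go wrong: O-alkylation and double alkylation competing with alkylation at C6. The fallback replaces direct alkylation by halogenation and cross-coupling, sets out from 15 and comes back at 17. Iodination of the only free carbon of ring A (N-iodosuccinimide, CH2Cl2, 0 °C) should give [(3R)-3,5,7-trihydroxy-6-iodo-2,2-dimethyl-3,4-dihydro-2H-chromen-8-yl](phenyl)methanone F5, and Stille coupling with tributyl(geranyl)stannane (Pd(PPh3)4, DMF, 80 °C) should give 17 with the E geometry retained.

**Further compounds**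
F1 | step 4 | {2-hydroxy-3-(3-methylbut-2-en-1-yl)-4,6-bis[(triisopropylsilyl)oxy]phenyl}(phenyl)methanone | CC(C)=CCc1c(O)c(C(=O)c2ccccc2)c(O[Si](C(C)C)(C(C)C)C(C)C)cc1O[Si](C(C)C)(C(C)C)C(C)C
F2 | step 4 | {3-{[(2R)-3,3-dimethyloxiran-2-yl]methyl}-2-hydroxy-4,6-bis[(triisopropylsilyl)oxy]phenyl}(phenyl)methanone | CC1(C)O[C@@H]1Cc2c(O)c(C(=O)c3ccccc3)c(O[Si](C(C)C)(C(C)C)C(C)C)cc2O[Si](C(C)C)(C(C)C)C(C)C
F3 | step 4 | {(3R)-3-hydroxy-2,2-dimethyl-5,7-bis[(triisopropylsilyl)oxy]-3,4-dihydro-2H-chromen-8-yl}(phenyl)methanone | O=C(c1ccccc1)c1c(O[Si](C(C)C)(C(C)C)C(C)C)cc(O[Si](C(C)C)(C(C)C)C(C)C)c2c1OC(C)(C)[C@H](O)C2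
F4 | step 5 | phenyl{(3R)-2,2-dimethyl-3-(4,4,5,5-tetramethyl-1,3,2-dioxaborolan-2-yl)-5,7-bis[(triisopropylsilyl)oxy]-3,4-dihydro-2H-chromen-8-yl}methanone | O=C(c1ccccc1)c1c(O[Si](C(C)C)(C(C)C)C(C)C)cc(O[Si](C(C)C)(C(C)C)C(C)C)c2c1OC(C)(C)[C@H](B3OC(C)(C)C(C)(C)O3)C2
F5 | step 6 | [(3R)-3,5,7-trihydroxy-6-iodo-2,2-dimethyl-3,4-dihydro-2H-chromen-8-yl](phenyl)methanone | O=C(c1ccccc1)c1c(O)c(I)c(O)c2c1OC(C)(C)[C@H](O)C2
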